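**Plan**
1. Feature used: in the 2,3-dihydrobenzofuran, C3 is a bare benzylic CH2 between aromatic C3a and the oxygen-bearing C2. The first cut is therefore C2–C3, a retro carbene insertion into the OCH2 of an aryl 2,2-diarylethyl ether, with a C3 ester as traceless activator.
2. The next cuts are the ring-A aryl–O–CH2 ether bond (Mitsunobu) and the bond from flavan C8 to the diarylmethine carbon (aryllithium plus aryl methyl ketone).
3. Forward: (+)-catechin is perbenzylated, brominated at C8, lithiated and added to 3',4'-bis(benzyloxy)acetophenone; dehydration and asymmetric hydroboration give the 2,2-diarylethanol.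
4. A 2-hydroxy-4,6-disilyloxyphenylacetate (made through a benzofuranone) is attached by Mitsunobu etherification; diazo transfer and Rh-carbene C–H insertion close the dihydrofuran, the only ring built (the chroman comes from catechin).
5. Ester hydrolysis, Barton decarboxylation, desilylation and hydrogenolysis finish the synthesis.
6. Stereochemistry: flavan C2/C3 come from (+)-catechin, the diarylmethine centre from catalyst-controlled hydroboration, dihydrofuran C2 from the chiral dirhodium catalyst; the C3 ester centre is erased.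

Key step: step 12

Remark on the chemistry: in steps 6 and 12 one antipode of the chiral catalyst is used. Which antipode is matched with the catechin-derived substrate cannot be predicted with confidence and is to be fixed by a pilot run with both; the route is written for the matched catalyst.

Abbreviations: ArB = 3,4-bis(benzyloxy)phenyl; Fl = (2R,3S)-3,5,7-tris(benzyloxy)-2-[3,4-bis(benzyloxy)phenyl]chroman-8-yl; TBS = tert-butyldimethylsilyl.

**Route**

Step 1
Reactants: 1 (+)-catechin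
Product: 2 5,7,3',4'-tetra-O-benzyl-(+)-catechin
Conditions: BnBr (4.4 equiv), K2CO3, DMF, 0 °C → rt
Reagents that add atoms: benzyl bromide, BrCc1ccccc1
Why: Williamson etherification; carbonate deprotonates only the four phenols, so the secondary 3-OH stays free and the flavan centres are untouched.

Step 2
Reactants: 2 5,7,3',4'-tetra-O-benzyl-(+)-catechin
Product: 3 3,5,7,3',4'-penta-O-benzyl-(+)-catechin
Conditions: NaH, BnBr, Bu4NI (cat.), THF/DMF, 0 °C → rt
Reagents that add atoms: benzyl bromide, BrCc1ccccc1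
Why: Williamson etherification of the secondary alkoxide; with no free phenol left, the base cannot open the pyran ring, so C2 and C3 keep their configuration.

Step 3
Reactants: 3 3,5,7,3',4'-penta-O-benzyl-(+)-catechin
Product: 4 8-bromo-3,5,7,3',4'-penta-O-benzyl-(+)-catechin
Conditions: NBS (1.0 equiv), CH2Cl2, −78 °C → rt
Reagents that add atoms: N-bromosuccinimide, O=C1CCC(=O)N1Br
Why: Electrophilic aromatic bromination; in 5,7-dibenzyloxyflavans C8 is the more reactive of the two free A-ring positions, and one equivalent at low temperature should stop at the monobromide.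

Step 4
Reactants: 4 8-bromo-3,5,7,3',4'-penta-O-benzyl-(+)-catechin; 5 1-[3,4-bis(benzyloxy)phenyl]ethanone
Product: 7 1-ArB-1-Fl-ethan-1-ol (both carbinol epimers), via 8-lithioflavan 6 (not isolated)
Conditions: n-BuLi (1.05 equiv), THF, −78 °C; then 5, −78 → −20 °C; aq. NH4Cl
Reagents that add atoms: none
Why: Bromine–lithium exchange followed by 1,2-addition of the 2,6-dialkoxyaryllithium to the ketone; the carbinol configuration is irrelevant because the centre becomes sp2 in step 5.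

Step 5
Reactants: 7 1-ArB-1-Fl-ethan-1-ol
Product: 8 8-{1-[3,4-bis(benzyloxy)phenyl]ethenyl}-3,5,7,3',4'-penta-O-benzyl-(+)-catechin
Conditions: p-TsOH·H2O (5 mol %), 4 Å MS, toluene, rt
Reagents that add atoms: none
Why: Acid-catalysed E1 dehydration through a doubly benzylic tertiary cation; only the methyl group carries β-hydrogens, so the 1,1-diarylethene is the single alkene.

Step 6
Reactants: 8 8-{1-[3,4-bis(benzyloxy)phenyl]ethenyl}-3,5,7,3',4'-penta-O-benzyl-(+)-catechin
Product: 10 (2R)-2-ArB-2-Fl-ethan-1-ol, via pinacol boronate 9 (not isolated)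
Conditions: Cu(OAc)2 (5 mol %), DTBM-SEGPHOS (5.5 mol %, antipode that gives 10), HBpin (1.5 equiv), THF, rt; then NaOH, H2O2, THF/H2O, 0 °C
Reagents that add atoms: hydrogen peroxide, OO; pinacolborane, CC1(C)OBOC1(C)C (boron is kept only in intermediate 9)
Why: Copper hydride-catalysed enantioselective anti-Markovnikov hydroboration of a 1,1-disubstituted aryl alkene, then oxidation of the C–B bond. Hydride goes to the internal carbon and sets the (R)-diarylmethine centre under ligand control; the di-ortho-substituted flavan aryl is twisted out of the alkene plane, so the catalyst should read it as the large non-conjugated substituent, as in α-alkylstyrenes.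

Step 7
Reactants: 11 2-(2,4,6-trimethoxyphenyl)acetic acid
Product: 13 4,6-dihydroxybenzofuran-2(3H)-one, via 2-(2,4,6-trihydroxyphenyl)acetic acid 12 (not isolated)
Conditions: BBr3 (5 equiv), CH2Cl2, −78 °C → rt; H2O; then p-TsOH (cat.), toluene, 60 °C
Reagents that add atoms: none
Why: Lewis-acid cleavage of the three aryl methyl ethers, then spontaneous five-membered lactonisation of the ortho-hydroxyphenylacetic acid; the lactone masks one ortho oxygen and so differentiates the three phenols.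

Step 8
Reactants: 13 4,6-dihydroxybenzofuran-2(3H)-one
Product: 14 4,6-bis(tert-butyldimethylsilyloxy)benzofuran-2(3H)-one
Conditions: TBSCl (2.3 equiv), imidazole, DMF, 0 °C → rt
Reagents that add atoms: tert-butyldimethylsilyl chloride, CC(C)(C)[Si](C)(C)Cl
Why: Standard silylation of the two free phenols; imidazole is too weak a base to enolise the lactone.

Step 9
Reactants: 14 4,6-bis(tert-butyldimethylsilyloxy)benzofuran-2(3H)-one
Product: 15 methyl 2-[2-hydroxy-4,6-bis(tert-butyldimethylsilyloxy)phenyl]acetate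
Conditions: NaOMe (1.0 equiv), MeOH/THF, −40 °C; AcOH
Reagents that add atoms: sodium methoxide, [Na+].[O-]C
Why: Methanolysis of an activated aryl lactone, as in the ring opening of benzofuran-2(3H)-one to methyl 2-hydroxyphenylacetate; one equivalent at low temperature with an acid quench should spare the aryl silyl ethers.

Step 10
Reactants: 10 (2R)-2-ArB-2-Fl-ethan-1-ol; 15 methyl 2-[2-hydroxy-4,6-bis(tert-butyldimethylsilyloxy)phenyl]acetate
Product: 16 methyl 2-{2-[(2R)-2-ArB-2-Fl-ethoxy]-4,6-bis(tert-butyldimethylsilyloxy)phenyl}acetate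
Conditions: PPh3, DIAD, toluene, 0 °C → rt
Reagents that add atoms: none
Why: Mitsunobu etherification of a primary alcohol with a phenol; substitution takes place at CH2, so the adjacent diarylmethine centre is not touched, and the non-polar solvent with an ion-paired phenoxide favours direct SN2 over aryl participation or elimination.

Step 11
Reactants: 16 methyl 2-{2-[(2R)-2-ArB-2-Fl-ethoxy]-4,6-bis(tert-butyldimethylsilyloxy)phenyl}acetate
Product: 17 methyl 2-diazo-2-{2-[(2R)-2-ArB-2-Fl-ethoxy]-4,6-bis(tert-butyldimethylsilyloxy)phenyl}acetate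
Conditions: p-ABSA (1.5 equiv), DBU (2 equiv), dry MeCN/CH2Cl2, 0 °C → rt
Reagents that add atoms: 4-acetamidobenzenesulfonyl azide, CC(=O)Nc1ccc(cc1)S(=O)(=O)N=[N+]=[N-]
Why: Regitz diazo transfer to an arylacetate, the usual entry to aryl diazoacetates; anhydrous conditions protect the aryl silyl ethers from DBU.

Step 12
Reactants: 17 methyl 2-diazo-2-{2-[(2R)-2-ArB-2-Fl-ethoxy]-4,6-bis(tert-butyldimethylsilyloxy)phenyl}acetate
Product: 18 methyl (2R,3R)-2-[(R)-ArB(Fl)methyl]-4,6-bis(tert-butyldimethylsilyloxy)-2,3-dihydrobenzofuran-3-carboxylate (cis; C2 has the spatial arrangement that is (S) in the target)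
Conditions: Rh2(PTTL)4 (2 mol %, antipode that gives 18), toluene (0.01 M), −60 → −20 °C
Reagents that add atoms: none
Why: Loss of N2 from 17 gives a donor/acceptor rhodium carbene that takes up an OCH2 hydrogen and forms C2–C3 in one three-centre transition state, the known dirhodium-catalysed intramolecular C–H insertion of 2-alkoxyaryl diazoacetates into the ether α-C–H to give cis-2,3-dihydrobenzofuran-3-carboxylates. The dihydrofuran closes by 1,5-insertion through a five-membered transition-state ring, the carbene carbon becoming C3 and the OCH2 carbon C2. C2 is set by the chiral carboxylate ligands, which select one of the two diastereotopic OCH2 hydrogens (insertion with retention) in matched pairing with the neighbouring (R)-diarylmethine centre; C3 follows as the cis isomer from the preferred ester orientation in the transition state and is deleted in step 14. The step needs site selectivity for OCH2 over the doubly benzylic methine C–H and the benzyl ether CH2 groups: the ether oxygen activates OCH2, the six-membered alternative at the crowded tertiary C–H is slower, ring A carries only silyl ethers so no other α-oxy C–H is within reach, and high dilution suppresses intermolecular attack on benzyl ethers. Low temperature in toluene should keep the catalyst-controlled selection high.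

Step 13
Reactants: 18 methyl (2R,3R)-2-[(R)-ArB(Fl)methyl]-4,6-bis(tert-butyldimethylsilyloxy)-2,3-dihydrobenzofuran-3-carboxylate
Product: 19 (2R,3R)-2-[(R)-ArB(Fl)methyl]-4,6-bis(tert-butyldimethylsilyloxy)-2,3-dihydrobenzofuran-3-carboxylic acid
Conditions: Me3SnOH (8 equiv), 1,2-dichloroethane, 80 °C; aq. HCl work-up
Reagents that add atoms: trimethyltin hydroxide, C[Sn](C)(C)O
Why: Mild, nearly neutral methyl ester cleavage that should leave aryl silyl ethers intact and should not open the ring by β-elimination of the aryloxide; epimerisation at C3 would not matter.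

Step 14
Reactants: 19 (2R,3R)-2-[(R)-ArB(Fl)methyl]-4,6-bis(tert-butyldimethylsilyloxy)-2,3-dihydrobenzofuran-3-carboxylic acid
Product: 21 (2S)-2-[(R)-ArB(Fl)methyl]-4,6-bis(tert-butyldimethylsilyloxy)-2,3-dihydrobenzofuran, via Barton ester 20 (not isolated)
Conditions: N-hydroxypyridine-2-thione, DCC, DMAP (cat.), CH2Cl2, 0 °C → rt, dark; then t-BuSH (excess), hν (tungsten lamp), rt
Reagents that add atoms: none
Why: Barton reductive decarboxylation; the benzylic C3 radical is trapped by the thiol faster than it can fragment, since the C2–O bond lies nearly orthogonal to the radical p-orbital in the five-membered ring, and C2 is not involved.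

Step 15
Reactants: 21 (2S)-2-[(R)-ArB(Fl)methyl]-4,6-bis(tert-butyldimethylsilyloxy)-2,3-dihydrobenzofuran
Product: 22 (2S)-2-[(R)-ArB(Fl)methyl]-2,3-dihydrobenzofuran-4,6-diol
Conditions: TBAF (2.5 equiv), AcOH (2.5 equiv), THF, 0 °C
Reagents that add atoms: none
Why: Fluoride cleavage of aryl silyl ethers; acetic acid buffers the phenoxides, which would otherwise be prone to air oxidation.

Step 16
Reactants: 22 (2S)-2-[(R)-ArB(Fl)methyl]-2,3-dihydrobenzofuran-4,6-diol
Product: 23 (2S)-2-{(R)-(3,4-dihydroxyphenyl)[(2R,3S)-2-(3,4-dihydroxyphenyl)-3,5,7-trihydroxychroman-8-yl]methyl}-2,3-dihydrobenzofuran-4,6-diol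
Conditions: H2 (1 atm), Pd(OH)2/C, THF/MeOH, rt
Reagents that add atoms: none
Why: Hydrogenolysis of the seven benzyl ethers under neutral conditions, which should leave the cyclic ether C–O bonds and all four stereocentres untouched.

**Compound list**
1 | (+)-catechin, (2R,3S)-2-(3,4-dihydroxyphenyl)chromane-3,5,7-triol | O[C@H]1Cc2c(O)cc(O)cc2O[C@@H]1c1ccc(O)c(O)c1 | starting material
2 | 5,7,3',4'-tetra-O-benzyl-(+)-catechin, (2R,3S) | c1c(OCc9ccccc9)cc(OCc9ccccc9)c3c1O[C@H](c1ccc(OCc9ccccc9)c(OCc9ccccc9)c1)[C@@H](O)C3 | intermediate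
3 | 3,5,7,3',4'-penta-O-benzyl-(+)-catechin, (2R,3S) | c1c(OCc9ccccc9)cc(OCc9ccccc9)c3c1O[C@H](c1ccc(OCc9ccccc9)c(OCc9ccccc9)c1)[C@@H](OCc9ccccc9)C3 | intermediate
4 | 8-bromo-3,5,7,3',4'-penta-O-benzyl-(+)-catechin, (2R,3S) | Brc1c(OCc9ccccc9)cc(OCc9ccccc9)c3c1O[C@H](c1ccc(OCc9ccccc9)c(OCc9ccccc9)c1)[C@@H](OCc9ccccc9)C3 | intermediate
5 | 1-[3,4-bis(benzyloxy)phenyl]ethanone | CC(=O)c1ccc(OCc9ccccc9)c(OCc9ccccc9)c1 | starting material
6 | 8-lithio-3,5,7,3',4'-penta-O-benzylcatechin (not isolated) | [Li]c1c(OCc9ccccc9)cc(OCc9ccccc9)c3c1O[C@H](c1ccc(OCc9ccccc9)c(OCc9ccccc9)c1)[C@@H](OCc9ccccc9)C3 | intermediate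
7 | 1-ArB-1-Fl-ethan-1-ol, both carbinol epimers | CC(O)(c1ccc(OCc9ccccc9)c(OCc9ccccc9)c1)c1c(OCc9ccccc9)cc(OCc9ccccc9)c3c1O[C@H](c1ccc(OCc9ccccc9)c(OCc9ccccc9)c1)[C@@H](OCc9ccccc9)C3 | intermediate
8 | 8-{1-[3,4-bis(benzyloxy)phenyl]ethenyl}-3,5,7,3',4'-penta-O-benzyl-(+)-catechin | C=C(c1ccc(OCc9ccccc9)c(OCc9ccccc9)c1)c1c(OCc9ccccc9)cc(OCc9ccccc9)c3c1O[C@H](c1ccc(OCc9ccccc9)c(OCc9ccccc9)c1)[C@@H](OCc9ccccc9)C3 | intermediate
9 | 2-[(2R)-2-ArB-2-Fl-ethyl]-4,4,5,5-tetramethyl-1,3,2-dioxaborolane (not isolated) | CC1(C)OB(OC1(C)C)C[C@H](c1ccc(OCc9ccccc9)c(OCc9ccccc9)c1)c1c(OCc9ccccc9)cc(OCc9ccccc9)c3c1O[C@H](c1ccc(OCc9ccccc9)c(OCc9ccccc9)c1)[C@@H](OCc9ccccc9)C3 | intermediate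
10 | (2R)-2-ArB-2-Fl-ethan-1-ol | OC[C@H](c1ccc(OCc9ccccc9)c(OCc9ccccc9)c1)c1c(OCc9ccccc9)cc(OCc9ccccc9)c3c1O[C@H](c1ccc(OCc9ccccc9)c(OCc9ccccc9)c1)[C@@H](OCc9ccccc9)C3 | intermediate
11 | 2-(2,4,6-trimethoxyphenyl)acetic acid | COc1cc(OC)c(CC(=O)O)c(OC)c1 | starting material
12 | 2-(2,4,6-trihydroxyphenyl)acetic acid (not isolated) | OC(=O)Cc1c(O)cc(O)cc1O | intermediate
13 | 4,6-dihydroxybenzofuran-2(3H)-one | O=C1Cc2c(O)cc(O)cc2O1 | intermediate
14 | 4,6-bis(tert-butyldimethylsilyloxy)benzofuran-2(3H)-one | O=C1Cc2c(O[Si](C)(C)C(C)(C)C)cc(O[Si](C)(C)C(C)(C)C)cc2O1 | intermediate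
15 | methyl 2-[2-hydroxy-4,6-bis(tert-butyldimethylsilyloxy)phenyl]acetate | COC(=O)Cc1c(O)cc(O[Si](C)(C)C(C)(C)C)cc1O[Si](C)(C)C(C)(C)C | intermediate
16 | methyl 2-{2-[(2R)-2-ArB-2-Fl-ethoxy]-4,6-bis(tert-butyldimethylsilyloxy)phenyl}acetate | COC(=O)Cc1c(O[Si](C)(C)C(C)(C)C)cc(O[Si](C)(C)C(C)(C)C)cc1OC[C@H](c1ccc(OCc9ccccc9)c(OCc9ccccc9)c1)c1c(OCc9ccccc9)cc(OCc9ccccc9)c3c1O[C@H](c1ccc(OCc9ccccc9)c(OCc9ccccc9)c1)[C@@H](OCc9ccccc9)C3 | intermediate
17 | methyl 2-diazo-2-{2-[(2R)-2-ArB-2-Fl-ethoxy]-4,6-bis(tert-butyldimethylsilyloxy)phenyl}acetate | COC(=O)C(=[N+]=[N-])c1c(O[Si](C)(C)C(C)(C)C)cc(O[Si](C)(C)C(C)(C)C)cc1OC[C@H](c1ccc(OCc9ccccc9)c(OCc9ccccc9)c1)c1c(OCc9ccccc9)cc(OCc9ccccc9)c3c1O[C@H](c1ccc(OCc9ccccc9)c(OCc9ccccc9)c1)[C@@H](OCc9ccccc9)C3 | intermediate (key-step precursor)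
18 | methyl (2R,3R)-cis-2-[(R)-ArB(Fl)methyl]-4,6-bis(tert-butyldimethylsilyloxy)-2,3-dihydrobenzofuran-3-carboxylate | COC(=O)[C@@H]1c2c(O[Si](C)(C)C(C)(C)C)cc(O[Si](C)(C)C(C)(C)C)cc2O[C@@H]1[C@H](c1ccc(OCc9ccccc9)c(OCc9ccccc9)c1)c1c(OCc9ccccc9)cc(OCc9ccccc9)c3c1O[C@H](c1ccc(OCc9ccccc9)c(OCc9ccccc9)c1)[C@@H](OCc9ccccc9)C3 | intermediate (key-step product)
19 | (2R,3R)-2-[(R)-ArB(Fl)methyl]-4,6-bis(tert-butyldimethylsilyloxy)-2,3-dihydrobenzofuran-3-carboxylic acid | OC(=O)[C@@H]1c2c(O[Si](C)(C)C(C)(C)C)cc(O[Si](C)(C)C(C)(C)C)cc2O[C@@H]1[C@H](c1ccc(OCc9ccccc9)c(OCc9ccccc9)c1)c1c(OCc9ccccc9)cc(OCc9ccccc9)c3c1O[C@H](c1ccc(OCc9ccccc9)c(OCc9ccccc9)c1)[C@@H](OCc9ccccc9)C3 | intermediate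
20 | 2-thioxopyridin-1(2H)-yl ester of acid 19 (Barton ester, not isolated) | S=C1C=CC=CN1OC(=O)[C@@H]1c2c(O[Si](C)(C)C(C)(C)C)cc(O[Si](C)(C)C(C)(C)C)cc2O[C@@H]1[C@H](c1ccc(OCc9ccccc9)c(OCc9ccccc9)c1)c1c(OCc9ccccc9)cc(OCc9ccccc9)c3c1O[C@H](c1ccc(OCc9ccccc9)c(OCc9ccccc9)c1)[C@@H](OCc9ccccc9)C3 | intermediate
21 | (2S)-2-[(R)-ArB(Fl)methyl]-4,6-bis(tert-butyldimethylsilyloxy)-2,3-dihydrobenzofuran | CC(C)(C)[Si](C)(C)Oc1cc(O[Si](C)(C)C(C)(C)C)c2c(c1)O[C@H]([C@H](c1ccc(OCc9ccccc9)c(OCc9ccccc9)c1)c1c(OCc9ccccc9)cc(OCc9ccccc9)c3c1O[C@H](c1ccc(OCc9ccccc9)c(OCc9ccccc9)c1)[C@@H](OCc9ccccc9)C3)C2 | intermediate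
22 | (2S)-2-[(R)-ArB(Fl)methyl]-2,3-dihydrobenzofuran-4,6-diol | Oc1cc(O)c2c(c1)O[C@H]([C@H](c1ccc(OCc9ccccc9)c(OCc9ccccc9)c1)c1c(OCc9ccccc9)cc(OCc9ccccc9)c3c1O[C@H](c1ccc(OCc9ccccc9)c(OCc9ccccc9)c1)[C@@H](OCc9ccccc9)C3)C2 | intermediate
23 | (2S)-2-{(R)-(3,4-dihydroxyphenyl)[(2R,3S)-2-(3,4-dihydroxyphenyl)-3,5,7-trihydroxychroman-8-yl]methyl}-2,3-dihydrobenzofuran-4,6-diol | Oc1cc(O)c2c(c1)O[C@H]([C@H](c1ccc(O)c(O)c1)c1c(O)cc(O)c3c1O[C@H](c1ccc(O)c(O)c1)[C@@H](O)C3)C2 | target

**Totals**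
Total step count: 16. Longest linear sequence: 13 steps (steps 1–6 and 10–16, from (+)-catechin).

**Steps most likely to fail**

Step 12. The carbene may take the wrong diastereotopic OCH2 hydrogen if catalyst and diarylmethine centre are mismatched. It may also insert at the crowded doubly benzylic C–H, or decay by dimerisation, because the di-ortho-substituted aryl ring is twisted out of conjugation with the carbene.
Fallback: close the same C2–C3 bond without the ester, by a cobalt(II) metalloradical C–H alkylation. It sets out from alcohol 10 and comes back at 21, so steps 13 and 14 fall away.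
- Commercial 2,4,6-trihydroxybenzaldehyde is silylated (TBSCl 2 equiv, imidazole; the chelated ortho-OH stays free) to 2-hydroxy-4,6-bis(tert-butyldimethylsilyloxy)benzaldehyde F1.
- Mitsunobu etherification of F1 with 10 gives 2-[(2R)-2-ArB-2-Fl-ethoxy]-4,6-bis(tert-butyldimethylsilyloxy)benzaldehyde F2.
- Condensation with TsNHNH2 gives the N-tosylhydrazone F3.
- With Cs2CO3 and a chiral D2-symmetric cobalt(II) amidoporphyrin, F3 releases the aryldiazomethane F4 in the flask. The cobalt carbene radical abstracts an OCH2 hydrogen by 1,5-hydrogen transfer and closes the ring by radical substitution, which should give 21 directly.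

Step 6. The catalyst has to tell two aryl groups apart on a hindered 1,1-diarylethene. Facial selection may be poor, or opposed by the flavan stereocentres, and hydrocupration may be slow.
Fallback: form the C8–methine bond and the stereocentre together by stereospecific Friedel–Crafts opening of an enantiopure aryl oxirane. It sets out from 3 and comes back at 10, bypassing steps 3–6.
- Ketone 5 is brominated (CuBr2, EtOAc/CHCl3) to 2-bromo-1-[3,4-bis(benzyloxy)phenyl]ethanone F5.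
- Corey–Bakshi–Shibata reduction with (R)-Me-CBS and BH3·SMe2 gives (R)-2-bromo-1-[3,4-bis(benzyloxy)phenyl]ethanol F6.
- K2CO3 in MeOH closes F6 to (R)-2-[3,4-bis(benzyloxy)phenyl]oxirane F7.
- In hexafluoroisopropanol at 0 °C, C8 of 3 should attack the benzylic carbon of F7 with inversion to give 10.

Step 11. Deprotonation of the electron-rich arylacetate, flanked by two ortho substituents, may be incomplete, and DBU may strip aryl silyl ethers.
Fallback: bring in the diazoester by palladium-catalysed arylation of methyl diazoacetate. It sets out from 10 and comes back at 17; steps 7–11 are then not needed.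
- Phloroglucinol is silylated (TBSCl 2 equiv, imidazole) to 3,5-bis(tert-butyldimethylsilyloxy)phenol F8.
- NIS iodinates ortho to the free OH, the position between the two silyloxy groups being shielded, to give 2-iodo-3,5-bis(tert-butyldimethylsilyloxy)phenol F9.
- Mitsunobu etherification with 10 gives 2-[(2R)-2-ArB-2-Fl-ethoxy]-4,6-bis(tert-butyldimethylsilyloxy)-1-iodobenzene F10.
- Coupling with methyl diazoacetate (Pd(PPh3)4, Ag2CO3, Et3N, toluene, rt) gives 17.

**Further compounds**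
F1 | step 12 | 2-hydroxy-4,6-bis(tert-butyldimethylsilyloxy)benzaldehyde | O=Cc1c(O)cc(O[Si](C)(C)C(C)(C)C)cc1O[Si](C)(C)C(C)(C)C
F2 | step 12 | 2-[(2R)-2-ArB-2-Fl-ethoxy]-4,6-bis(tert-butyldimethylsilyloxy)benzaldehyde | O=Cc1c(O[Si](C)(C)C(C)(C)C)cc(O[Si](C)(C)C(C)(C)C)cc1OC[C@H](c1ccc(OCc9ccccc9)c(OCc9ccccc9)c1)c1c(OCc9ccccc9)cc(OCc9ccccc9)c3c1O[C@H](c1ccc(OCc9ccccc9)c(OCc9ccccc9)c1)[C@@H](OCc9ccccc9)C3
F3 | step 12 | (E)-N-tosylhydrazone of F2 | Cc1ccc(cc1)S(=O)(=O)N/N=C/c1c(O[Si](C)(C)C(C)(C)C)cc(O[Si](C)(C)C(C)(C)C)cc1OC[C@H](c1ccc(OCc9ccccc9)c(OCc9ccccc9)c1)c1c(OCc9ccccc9)cc(OCc9ccccc9)c3c1O[C@H](c1ccc(OCc9ccccc9)c(OCc9ccccc9)c1)[C@@H](OCc9ccccc9)C3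
F4 | step 12 | {2-[(2R)-2-ArB-2-Fl-ethoxy]-4,6-bis(tert-butyldimethylsilyloxy)phenyl}diazomethane | [N-]=[N+]=Cc1c(O[Si](C)(C)C(C)(C)C)cc(O[Si](C)(C)C(C)(C)C)cc1OC[C@H](c1ccc(OCc9ccccc9)c(OCc9ccccc9)c1)c1c(OCc9ccccc9)cc(OCc9ccccc9)c3c1O[C@H](c1ccc(OCc9ccccc9)c(OCc9ccccc9)c1)[C@@H](OCc9ccccc9)C3
F5 | step 6 | 2-bromo-1-[3,4-bis(benzyloxy)phenyl]ethanone | BrCC(=O)c1ccc(OCc9ccccc9)c(OCc9ccccc9)c1
F6 | step 6 | (R)-2-bromo-1-[3,4-bis(benzyloxy)phenyl]ethanol | BrC[C@H](O)c1ccc(OCc9ccccc9)c(OCc9ccccc9)c1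
F7 | step 6 | (R)-2-[3,4-bis(benzyloxy)phenyl]oxirane | C1[C@H](O1)c1ccc(OCc9ccccc9)c(OCc9ccccc9)c1
F8 | step 11 | 3,5-bis(tert-butyldimethylsilyloxy)phenol | Oc1cc(O[Si](C)(C)C(C)(C)C)cc(O[Si](C)(C)C(C)(C)C)c1
F9 | step 11 | 2-iodo-3,5-bis(tert-butyldimethylsilyloxy)phenol | Oc1cc(O[Si](C)(C)C(C)(C)C)cc(O[Si](C)(C)C(C)(C)C)c1I
F10 | step 11 | 2-[(2R)-2-ArB-2-Fl-ethoxy]-4,6-bis(tert-butyldimethylsilyloxy)-1-iodobenzene | Ic1c(O[Si](C)(C)C(C)(C)C)cc(O[Si](C)(C)C(C)(C)C)cc1OC[C@H](c1ccc(OCc9ccccc9)c(OCc9ccccc9)c1)c1c(OCc9ccccc9)cc(OCc9ccccc9)c3c1O[C@H](c1ccc(OCc9ccccc9)c(OCc9ccccc9)c1)[C@@H](OCc9ccccc9)C3
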